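The retrosynthesis first cuts the O3–S bond and the three benzyl masks on O5, O7 and O4', then the C3–O bond, then ring C at C4a–C4, C4–C3 and O1–C2 in one operation.
The enabling feature lies in ring C: the C4 carbonyl sits between C4a of ring A and the C3=C2 unit that bears ring B, and O1 sits on C8a next to C4a. C4 can therefore be carbon monoxide placed between an ortho-acyloxy aryl iodide and an arylalkyne.
In the forward direction, ring A is bought as a dibenzyl ether of phloroglucinol, iodinated next to its free OH and acetylated. Ring B comes with the bought alkyne, and ring C, the only ring built, closes in the palladium-catalysed three-component step.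
Only one oxygen next to the iodine is amine-labile, and O5, O7 and O4' are already benzylated, so the flavone emerges fully protected. C3 is then hydroxylated by lithiation, borylation and oxidation, its lone OH is sulfated, and the benzyl groups are removed.
The target has no stereocentre and no stereogenic double bond, so no configuration has to be set.

Key step: step 3

Assumption: the target is taken as the free hydrogen sulfate as drawn; because aryl hydrogen sulfates hydrolyse under their own acidity, the ester is carried as its triethylammonium salt and protonated only in the last operation, cold, followed by freeze-drying.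

Step 1
Reactants: 1 3,5-bis(benzyloxy)phenol
Product: 2 3,5-bis(benzyloxy)-2-iodophenol (iodine between the OH-bearing and one OBn-bearing carbon)
Conditions: NIS (1.0 equiv), CH2Cl2, −20 → 0 °C, dark
Reagents that add atoms: N-iodosuccinimide, O=C1CCC(=O)N1I
Why: Electrophilic aromatic iodination of a phloroglucinol-type ring in which all three free positions are activated, but the two equivalent sites ortho to the hydroxyl are less crowded than the single site between the two benzyloxy groups and are favoured by hydrogen-bond-guided delivery of iodine from NIS in a non-polar solvent, so the 2-iodide should dominate and the minor 4-iodide is removed by chromatography.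

Step 2
Reactants: 2 3,5-bis(benzyloxy)-2-iodophenol
Product: 3 3,5-bis(benzyloxy)-2-iodophenyl acetate
Conditions: Ac2O, pyridine, DMAP (cat.), CH2Cl2, 0 °C → rt
Reagents that add atoms: acetic anhydride, CC(=O)OC(C)=O
Why: DMAP-catalysed O-acetylation of a phenol, which lowers the electron density at the carbon–iodine bond, prevents phenoxide formation before the coupling and serves as the amine-labile mask of the future O1.

Step 3
Reactants: 3 3,5-bis(benzyloxy)-2-iodophenyl acetate; 4 1-(benzyloxy)-4-ethynylbenzene; 5 carbon monoxide
Product: 8 5,7-bis(benzyloxy)-2-[4-(benzyloxy)phenyl]-4H-chromen-4-one (tri-O-benzylapigenin), via acetoxy ynone 6 (not isolated), via enaminone phenol 7 (not isolated)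
Conditions: PdCl2(PPh3)2 (5 mol %), dppp (5 mol %), CO (1 atm, balloon), Et2NH (solvent), 40 → 60 °C, no copper salt
Reagents that add atoms: carbon monoxide 5, [C-]#[O+] (also listed as reactant); diethylamine, CCNCC (its atoms stand only in intermediate 7 and leave again)
Why: PdCl2(PPh3)2 is reduced in the flask to zerovalent palladium, which inserts into the carbon–iodine bond of 3; CO insertion gives an aroylpalladium iodide, and alkyne 4, bound to palladium and deprotonated by Et2NH, is joined to the acyl carbon by reductive elimination, so that ynone 6 carries the new C4a–C4 and C4–C3 bonds. Diethylamine then adds to the β-carbon of the ynone and aminolyses the aryl acetate, which gives enaminone phenol 7. The freed phenol oxygen attacks the amine-bearing β-carbon and expels Et2NH, a 6-endo-trig addition–elimination that forms O1–C2 and closes ring C, the only ring made in this step. The closest known reaction type is the carbonylative Sonogashira annulation of ortho-iodophenol acetates with terminal arylalkynes to flavones. No stereocentre is formed, and the geometry of the double bond in 7 is lost on closure. Three selectivities are needed: CO uptake before alkynylation, secured by the CO atmosphere, the absence of copper and the ready migration of an electron-rich aryl group to CO; six-membered (flavone) over five-membered (aurone) closure, secured by the enaminone, whose electrophilic site is the β-carbon; and a single ring-closing oxygen, secured because only the acetate of 3 is amine-labile while the other ortho oxygen stays a benzyl ether.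

Step 4
Reactants: 8 5,7-bis(benzyloxy)-2-[4-(benzyloxy)phenyl]-4H-chromen-4-one
Product: 11 5,7-bis(benzyloxy)-2-[4-(benzyloxy)phenyl]-3-hydroxy-4H-chromen-4-one (5,7,4'-tri-O-benzylkaempferol), via 3-lithioflavone 9 (not isolated), via lithium flavonylborate 10 (not isolated)
Conditions: LiN(iPr)2, THF, −78 °C; B(OMe)3, −78 → 0 °C; AcOH, 30% aq H2O2, 0 °C → rt
Reagents that add atoms: lithium diisopropylamide, [Li]N(C(C)C)C(C)C (Li of 9 and 10); trimethyl borate, COB(OC)OC (boron unit of 10); hydrogen peroxide, OO (the C3 oxygen of 11)
Why: Lithiation–borylation–oxidation, a known way from flavones to flavonols, in which C3–H is the most acidic C–H (sp2, next to C4=O, lithium held by the carbonyl oxygen), the amide base at −78 °C should leave aryl benzyl ethers alone, and peroxide triggers the usual 1,2-shift of C3 from boron to oxygen.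

Step 5
Reactants: 11 5,7-bis(benzyloxy)-2-[4-(benzyloxy)phenyl]-3-hydroxy-4H-chromen-4-one
Product: 12 triethylammonium 5,7-bis(benzyloxy)-2-[4-(benzyloxy)phenyl]-4-oxo-4H-chromen-3-yl sulfate
Conditions: Et3N·SO3, Et3N, DMF, 50 °C; SiO2 (CH2Cl2/MeOH/Et3N)
Reagents that add atoms: sulfur trioxide–triethylamine complex, CC[N+](CC)(CC)S(=O)(=O)[O-]
Why: O-sulfation with an amine–sulfur trioxide complex, in which site selectivity is settled by the protecting-group pattern because the 3-OH is the only hydroxyl in 11, and the lipophilic triethylammonium salt should be stable to chromatography on base-washed silica.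

Step 6
Reactants: 12 triethylammonium 5,7-bis(benzyloxy)-2-[4-(benzyloxy)phenyl]-4-oxo-4H-chromen-3-yl sulfate
Product: 14 kaempferol 3-O-sulfate (5,7-dihydroxy-2-(4-hydroxyphenyl)-4-oxo-4H-chromen-3-yl hydrogen sulfate), via triethylammonium kaempferol 3-sulfate 13 (not isolated)
Conditions: H2 (1 atm), 10% Pd/C, THF/MeOH, rt; filter; sulfonic acid cation-exchange resin (H+ form), MeOH/H2O, 0 °C; freeze-dry
Reagents that add atoms: none
Why: Catalytic hydrogenolysis of aryl benzyl ethers, which under neutral conditions should spare the aryl sulfate salt and the tetrasubstituted C2=C3 bond of the flavonol, followed by cation exchange that swaps triethylammonium for a proton.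

Compound list
1 | 3,5-bis(benzyloxy)phenol | Oc1cc(OCc2ccccc2)cc(OCc2ccccc2)c1 | starting material
2 | 3,5-bis(benzyloxy)-2-iodophenol | Oc1cc(OCc2ccccc2)cc(OCc2ccccc2)c1I | intermediate
3 | 3,5-bis(benzyloxy)-2-iodophenyl acetate | CC(=O)Oc1cc(OCc2ccccc2)cc(OCc2ccccc2)c1I | intermediate
4 | 1-(benzyloxy)-4-ethynylbenzene | C#Cc1ccc(OCc2ccccc2)cc1 | starting material
5 | carbon monoxide | [C-]#[O+] | starting material
6 | 3,5-bis(benzyloxy)-2-{3-[4-(benzyloxy)phenyl]prop-2-ynoyl}phenyl acetate (not isolated) | CC(=O)Oc1cc(OCc2ccccc2)cc(OCc2ccccc2)c1C(=O)C#Cc1ccc(OCc2ccccc2)cc1 | intermediate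
7 | (E)-1-[2,4-bis(benzyloxy)-6-hydroxyphenyl]-3-[4-(benzyloxy)phenyl]-3-(diethylamino)prop-2-en-1-one (not isolated; drawn as the E isomer, geometry without consequence) | CCN(CC)/C(=C/C(=O)c1c(O)cc(OCc2ccccc2)cc1OCc1ccccc1)c1ccc(OCc2ccccc2)cc1 | intermediate
8 | 5,7-bis(benzyloxy)-2-[4-(benzyloxy)phenyl]-4H-chromen-4-one | O=c1cc(-c2ccc(OCc3ccccc3)cc2)oc2cc(OCc3ccccc3)cc(OCc3ccccc3)c12 | intermediate
9 | {5,7-bis(benzyloxy)-2-[4-(benzyloxy)phenyl]-4-oxo-4H-chromen-3-yl}lithium (not isolated) | [Li]c1c(-c2ccc(OCc3ccccc3)cc2)oc2cc(OCc3ccccc3)cc(OCc3ccccc3)c2c1=O | intermediate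
10 | lithium {5,7-bis(benzyloxy)-2-[4-(benzyloxy)phenyl]-4-oxo-4H-chromen-3-yl}trimethoxyborate (not isolated) | [Li+].CO[B-](OC)(OC)c1c(-c2ccc(OCc3ccccc3)cc2)oc2cc(OCc3ccccc3)cc(OCc3ccccc3)c2c1=O | intermediate
11 | 5,7-bis(benzyloxy)-2-[4-(benzyloxy)phenyl]-3-hydroxy-4H-chromen-4-one | O=c1c(O)c(-c2ccc(OCc3ccccc3)cc2)oc2cc(OCc3ccccc3)cc(OCc3ccccc3)c12 | intermediate
12 | triethylammonium 5,7-bis(benzyloxy)-2-[4-(benzyloxy)phenyl]-4-oxo-4H-chromen-3-yl sulfate | CC[NH+](CC)CC.O=c1c(OS(=O)(=O)[O-])c(-c2ccc(OCc3ccccc3)cc2)oc2cc(OCc3ccccc3)cc(OCc3ccccc3)c12 | intermediate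
13 | triethylammonium 5,7-dihydroxy-2-(4-hydroxyphenyl)-4-oxo-4H-chromen-3-yl sulfate (not isolated) | CC[NH+](CC)CC.O=c1c(OS(=O)(=O)[O-])c(-c2ccc(O)cc2)oc2cc(O)cc(O)c12 | intermediate
14 | kaempferol 3-O-sulfate | O=c1c(OS(=O)(=O)O)c(-c2ccc(O)cc2)oc2cc(O)cc(O)c12 | target

Total step count: 6. Longest linear sequence: 6 steps (1 → 14). Compounds 4 and 5 enter as bought.

Steps most likely to fail

Risk 1, the key step (step 3). Oxidative addition may be slow, because the carbon–iodine bond is flanked by two oxygen substituents on an electron-rich ring while CO occupies the palladium. The acetate may also be aminolysed before coupling, diethylamine may intercept the aroylpalladium (aminocarbonylation), or the alkyne may couple without CO uptake.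

The fallback forms the same three bonds without palladium and takes C4 from a carbamoyl chloride. It sets out from iodophenol 2 and alkyne 4 and comes back at flavone 8. Phenol 2 is protected (MOMCl, iPr2NEt, CH2Cl2) as 1,5-bis(benzyloxy)-2-iodo-3-(methoxymethoxy)benzene F1. Alkyne 4 is deprotonated with n-BuLi (THF, −78 °C) to lithium [4-(benzyloxy)phenyl]acetylide F2. This is acylated with N-methoxy-N-methylcarbamoyl chloride to the Weinreb amide 3-[4-(benzyloxy)phenyl]-N-methoxy-N-methylprop-2-ynamide F3.

Iodine–lithium exchange on F1 (n-BuLi, THF, −78 °C) gives [2,4-bis(benzyloxy)-6-(methoxymethoxy)phenyl]lithium F4. It adds to F3 and, after an NH4Cl quench, should give 1-[2,4-bis(benzyloxy)-6-(methoxymethoxy)phenyl]-3-[4-(benzyloxy)phenyl]prop-2-yn-1-one F5. HCl in MeOH/THF removes the acetal to give 1-[2,4-bis(benzyloxy)-6-hydroxyphenyl]-3-[4-(benzyloxy)phenyl]prop-2-yn-1-one F6. Et2NH in EtOH then takes F6 through enaminone 7 to 8.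

Risk 2, the C3 hydroxylation (step 4). The amide base may deprotonate a benzylic CH2, most likely that of the O5 benzyl group held near the lithium-binding carbonyl. It may also add at C2 with opening of the pyranone. The hindered C3 anion may be captured incompletely by the borate, so that flavone is returned.

The fallback replaces deprotonation by electrophilic oxygen transfer to C2=C3. It sets out from 8 and comes back at 11. Dimethyldioxirane (acetone/CH2Cl2, 0 °C) should epoxidise the enol-ether double bond to racemic 5,7-bis(benzyloxy)-2-[4-(benzyloxy)phenyl]-2,3-epoxychroman-4-one F7. A catalytic amount of p-TsOH in CH2Cl2 opens the oxirane at the oxygen- and aryl-stabilised C2 and, by loss of H3, isomerises it to 11.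

Risk 3, the final deprotection (step 6). The sulfate ester may be lost by solvolysis if hydrogenolysis is slow. The O5 benzyl group is the most hindered, and sulfur-containing residues from step 5 can deactivate the palladium surface. C2=C3 may be over-reduced on long exposure, and the acid form may hydrolyse itself during the ion exchange.

The fallback masks the sulfate as a neutral diester that can be purified on silica. The diester is unmasked together with the benzyl ethers under buffered transfer hydrogenolysis. The fallback sets out from 11 and comes back at 14. Flavonol 11 reacts with 2,2,2-trichloroethyl chlorosulfate (Et3N, DMAP, THF) to give 5,7-bis(benzyloxy)-2-[4-(benzyloxy)phenyl]-4-oxo-4H-chromen-3-yl 2,2,2-trichloroethyl sulfate F8. Treatment with 10% Pd/C and HCO2NH4 (MeOH/THF, rt) cleaves the three benzyl ethers and fragments the trichloroethyl group reductively to ammonium kaempferol 3-sulfate F9. A brief cold passage through the sulfonic acid resin (H+ form) then gives 14.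

Further compounds
F1 | step 3 | 1,5-bis(benzyloxy)-2-iodo-3-(methoxymethoxy)benzene | COCOc1cc(OCc2ccccc2)cc(OCc2ccccc2)c1I
F2 | step 3 | lithium [4-(benzyloxy)phenyl]acetylide | [Li]C#Cc1ccc(OCc2ccccc2)cc1
F3 | step 3 | 3-[4-(benzyloxy)phenyl]-N-methoxy-N-methylprop-2-ynamide | CON(C)C(=O)C#Cc1ccc(OCc2ccccc2)cc1
F4 | step 3 | [2,4-bis(benzyloxy)-6-(methoxymethoxy)phenyl]lithium | COCOc1cc(OCc2ccccc2)cc(OCc2ccccc2)c1[Li]
F5 | step 3 | 1-[2,4-bis(benzyloxy)-6-(methoxymethoxy)phenyl]-3-[4-(benzyloxy)phenyl]prop-2-yn-1-one | COCOc1cc(OCc2ccccc2)cc(OCc2ccccc2)c1C(=O)C#Cc1ccc(OCc2ccccc2)cc1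
F6 | step 3 | 1-[2,4-bis(benzyloxy)-6-hydroxyphenyl]-3-[4-(benzyloxy)phenyl]prop-2-yn-1-one | Oc1cc(OCc2ccccc2)cc(OCc2ccccc2)c1C(=O)C#Cc1ccc(OCc2ccccc2)cc1
F7 | step 4 | racemic 5,7-bis(benzyloxy)-2-[4-(benzyloxy)phenyl]-2,3-epoxychroman-4-one (oxirane necessarily cis-fused; one enantiomer drawn) | O=C1[C@@H]2O[C@]2(c2ccc(OCc3ccccc3)cc2)Oc2cc(OCc3ccccc3)cc(OCc3ccccc3)c12
F8 | step 6 | 5,7-bis(benzyloxy)-2-[4-(benzyloxy)phenyl]-4-oxo-4H-chromen-3-yl 2,2,2-trichloroethyl sulfate | O=c1c(OS(=O)(=O)OCC(Cl)(Cl)Cl)c(-c2ccc(OCc3ccccc3)cc2)oc2cc(OCc3ccccc3)cc(OCc3ccccc3)c12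
F9 | step 6 | ammonium kaempferol 3-sulfate | [NH4+].O=c1c(OS(=O)(=O)[O-])c(-c2ccc(O)cc2)oc2cc(O)cc(O)c12
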